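**Retrosynthetic overview**
- The strategy rests on the central oxazole. Its C5(indol-3-yl)=C4(H)–N3 edge has the connectivity of C4(indolyl)=C5(H)–N1 in a 4-(indol-3-yl)-1H-1,2,3-triazole. Its C2(pyrrol-2-yl)/O1 pair is a pyrrole-2-carbonyl group, so the oxazole is that triazole with dinitrogen exchanged for C=O.
- C4–I is cut first, by late magnesiation/iodination of the bis-N-silylated 2,5-disubstituted oxazole. N3–C2 (N-acylation) and O1–C5 (closure after loss of dinitrogen) are then cut together.
- The triazole goes back through the 3-(2-nitrovinyl)indole and the 3-carbaldehyde to 6-bromo-4-methoxyindole. The acyl partner goes back to 1-tosylpyrrole by C2 lithiation, CO2 and acid chloride formation.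
- Ring order: indole and pyrrole are bought, the triazole ring is built in step 3, and it is converted into the oxazole ring in step 6.

Key step: step 6

Remark on the chemistry: the target has no stereocentre. The only stereo-element on the way is the E-alkene of the nitrovinyl compound, which is consumed in step 3. 6-Bromo-4-methoxy-1H-indole and 1-tosylpyrrole are taken as purchasable.

Step 1
Reactants: 1 6-bromo-4-methoxy-1H-indole
Product: 3 6-bromo-4-methoxy-1H-indole-3-carbaldehyde, via iminium chloride 2 (not isolated)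
Conditions: POCl3 (1.2 equiv), DMF, 0 → 40 °C; then aq NaOH, 0 → 60 °C
Reagents that add atoms: N,N-dimethylformamide CN(C)C=O; water O
Why: Vilsmeier–Haack formylation attacks the most nucleophilic indole position, C3, which the 4-methoxy group activates further, and the aryl bromide is inert to the chloroiminium electrophile.

Step 2
Reactants: 3 6-bromo-4-methoxy-1H-indole-3-carbaldehyde; 4 nitromethane
Product: 5 6-bromo-4-methoxy-3-[(E)-2-nitrovinyl]-1H-indole
Conditions: NH4OAc (0.5 equiv), MeNO2 (solvent), 100 °C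
Reagents that add atoms: none
Why: Henry (nitroaldol) condensation under ammonium acetate catalysis is the standard conversion of indole-3-carbaldehydes into 3-(2-nitrovinyl)indoles, and dehydration should give the conjugated, thermodynamically preferred E-alkene.

Step 3
Reactants: 5 6-bromo-4-methoxy-3-[(E)-2-nitrovinyl]-1H-indole; 6 sodium azide
Product: 7 4-(6-bromo-4-methoxy-1H-indol-3-yl)-1H-1,2,3-triazole
Conditions: NaN3 (1.5 equiv), p-TsOH·H2O (0.3 equiv), DMF, 60–80 °C
Reagents that add atoms: none
Why: In this formal [3+2] cycloaddition of azide with a nitroalkene, azide adds to the indole-bearing carbon, the ring closes and nitrite leaves to aromatise the NH-triazole, while the proton shuttle suppresses anionic oligomerisation and excess azide destroys any nitrous acid.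

Step 4
Reactants: 8 1-(p-tolylsulfonyl)pyrrole
Product: 10 1-(p-tolylsulfonyl)-1H-pyrrole-2-carboxylic acid, via 2-lithio-1-tosylpyrrole 9 (not isolated)
Conditions: LiN(iPr)2 (1.1 equiv), THF, −78 °C; CO2 (dry gas), −78 °C → rt; aq HCl
Reagents that add atoms: carbon dioxide O=C=O
Why: In this directed alpha-lithiation of an N-sulfonylpyrrole the sulfonyl oxygen guides the amide base to C2–H, which at −78 °C is removed faster than a tolyl methyl proton, and carboxylation of the heteroaryllithium gives the acid.

Step 5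
Reactants: 10 1-(p-tolylsulfonyl)-1H-pyrrole-2-carboxylic acid
Product: 11 1-(p-tolylsulfonyl)-1H-pyrrole-2-carbonyl chloride
Conditions: (COCl)2 (1.5 equiv), DMF (cat.), CH2Cl2, 0 °C → rt; evaporate, use directly
Reagents that add atoms: oxalyl chloride O=C(Cl)C(=O)Cl
Why: Acid chloride formation through the catalytic chloroiminium species runs under mild, non-nucleophilic conditions that leave the N-sulfonyl group untouched, and the by-products are gases.

Step 6
Reactants: 7 4-(6-bromo-4-methoxy-1H-indol-3-yl)-1H-1,2,3-triazole; 11 1-(p-tolylsulfonyl)-1H-pyrrole-2-carbonyl chloride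
Product: 15 6-bromo-4-methoxy-3-[2-(1-tosyl-1H-pyrrol-2-yl)-1,3-oxazol-5-yl]-1H-indole, via 2-acyl-2H-triazole 12 (not isolated), via 1-acyl-1H-triazole 13 (not isolated), via diazo imine 14 (not isolated)
Conditions: 11 (1.1 equiv), Et3N (1.1 equiv), dry ClCH2CH2Cl, 0 °C → rt; then CF3SO3H (0.5 equiv), rt → 60 °C until gas evolution ends; aq NaHCO3
Reagents that add atoms: none
Why: The triazole NH, by far the most acidic N–H present, is acylated (N3–C2 of the oxazole) to give mainly the 2-acyl isomer 12, which under acid exchanges its acyl group between the ring nitrogens and so feeds the 1-acyl isomer 13; the acceptor on N1 weakens the N1–N2 bond and 13 opens by ring-chain tautomerism to the alpha-diazo N-acylimine 14. Protonation of 14 and loss of dinitrogen leave a cation on the indole-bearing carbon that is spread over the indole as a 3-alkylidene-indoleninium ion, the acyl oxygen adds to it (O1–C5), and loss of a proton gives the aromatic oxazole and returns the acid. The closest known reaction type is the thermal or Brønsted-acid-promoted denitrogenative ring transformation of N-acyl-4-aryl-1,2,3-triazoles into 2,5-disubstituted oxazoles, the triazole relative of the tetrazole to 1,3,4-oxadiazole conversion with acid chlorides. The one ring that closes does so in a five-membered endo mode at a linear cationic carbon, which is the same event as the 6π 1,5-electrocyclisation of the acylimino carbene, and no stereocentre is created. The step needs the indole at C5 and hydrogen at C4: acylation at N3 is crowded by the indole and its peri methoxy group and opening from there would put the charge on an unsubstituted carbon, so only 13 loses dinitrogen and the interconverting isomers drain through it. It also needs oxygen to win the cation: the tosyl group bars the pyrrole nitrogen from a competing six-ring closure, and capture by chloride or triflate should be reversible at so donor-stabilised a centre, whereas O-closure ends in aromatisation.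

Step 7
Reactants: 15 6-bromo-4-methoxy-3-[2-(1-tosyl-1H-pyrrol-2-yl)-1,3-oxazol-5-yl]-1H-indole
Product: 16 6-bromo-4-methoxy-3-[2-(1H-pyrrol-2-yl)-1,3-oxazol-5-yl]-1H-indole
Conditions: NaOH (2 M aq, 3 equiv), MeOH/THF, 50 °C; then aq HCl to pH 7
Reagents that add atoms: none
Why: Base-mediated N-desulfonylation by attack at sulfur is easy here because the 2-(oxazolyl)pyrrolide is a good leaving group, and aryl bromide, methyl ether and oxazole are inert to aqueous hydroxide at this temperature.

Step 8
Reactants: 16 6-bromo-4-methoxy-3-[2-(1H-pyrrol-2-yl)-1,3-oxazol-5-yl]-1H-indole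
Product: 17 6-bromo-4-methoxy-1-(triisopropylsilyl)-3-{2-[1-(triisopropylsilyl)-1H-pyrrol-2-yl]-1,3-oxazol-5-yl}-1H-indole
Conditions: NaH (2.5 equiv), THF/DMF (4:1), 0 °C; iPr3SiCl (2.4 equiv), 0 °C → rt
Reagents that add atoms: chlorotriisopropylsilane CC(C)[Si](Cl)(C(C)C)C(C)C
Why: N-silylation of the two sodium azolides removes both acidic protons, and the bulky, non-directing silyl groups screen indole C2/C7 and pyrrole C5 from the base of the next step.

Step 9
Reactants: 17 6-bromo-4-methoxy-1-(triisopropylsilyl)-3-{2-[1-(triisopropylsilyl)-1H-pyrrol-2-yl]-1,3-oxazol-5-yl}-1H-indole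
Product: 19 6-bromo-3-{4-iodo-2-[1-(triisopropylsilyl)-1H-pyrrol-2-yl]-1,3-oxazol-5-yl}-4-methoxy-1-(triisopropylsilyl)-1H-indole, via oxazol-4-ylmagnesium chloride 18 (not isolated)
Conditions: TMPMgCl·LiCl (1.5 equiv), THF, −20 → 0 °C; I2 (1.5 equiv) in THF, −40 → 0 °C; aq Na2S2O3
Reagents that add atoms: iodine II
Why: Deprotonative magnesiation with the hindered, non-nucleophilic amide base is known to take 2,5-disubstituted oxazoles at C4 with magnesium held by N3, it does not enter Br/Mg exchange, and iodinolysis of the C–Mg bond places iodine only where magnesium sat.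

Step 10
Reactants: 19 6-bromo-3-{4-iodo-2-[1-(triisopropylsilyl)-1H-pyrrol-2-yl]-1,3-oxazol-5-yl}-4-methoxy-1-(triisopropylsilyl)-1H-indole
Product: 20 6-bromo-3-[4-iodo-2-(1H-pyrrol-2-yl)-1,3-oxazol-5-yl]-4-methoxy-1H-indole (target)
Conditions: Bu4NF (2.5 equiv), THF, 0 °C; H2O
Reagents that add atoms: none
Why: Fluoride-mediated N-desilylation is driven by Si–F bond formation and releases both azole NH groups at low temperature without touching the C–I or C–Br bond.

**Compound list**
1 | 6-bromo-4-methoxy-1H-indole | COc1cc(Br)cc2[nH]ccc12 | starting material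
2 | [(6-bromo-4-methoxy-1H-indol-3-yl)methylene]dimethyliminium chloride | COc1cc(Br)cc2[nH]cc(C=[N+](C)C)c12.[Cl-] | intermediate
3 | 6-bromo-4-methoxy-1H-indole-3-carbaldehyde | COc1cc(Br)cc2[nH]cc(C=O)c12 | intermediate
4 | nitromethane | C[N+](=O)[O-] | starting material
5 | 6-bromo-4-methoxy-3-[(E)-2-nitrovinyl]-1H-indole | COc1cc(Br)cc2[nH]cc(/C=C/[N+](=O)[O-])c12 | intermediate
6 | sodium azide | [Na+].[N-]=[N+]=[N-] | starting material
7 | 4-(6-bromo-4-methoxy-1H-indol-3-yl)-1H-1,2,3-triazole | COc1cc(Br)cc2[nH]cc(-c3c[nH]nn3)c12 | intermediate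
8 | 1-(p-tolylsulfonyl)pyrrole | Cc1ccc(S(=O)(=O)n2cccc2)cc1 | starting material
9 | 2-lithio-1-(p-tolylsulfonyl)pyrrole | Cc1ccc(S(=O)(=O)n2cccc2[Li])cc1 | intermediate
10 | 1-(p-tolylsulfonyl)-1H-pyrrole-2-carboxylic acid | Cc1ccc(S(=O)(=O)n2cccc2C(=O)O)cc1 | intermediate
11 | 1-(p-tolylsulfonyl)-1H-pyrrole-2-carbonyl chloride | O=C(Cl)c1cccn1S(=O)(=O)c1ccc(C)cc1 | intermediate
12 | [4-(6-bromo-4-methoxy-1H-indol-3-yl)-2H-1,2,3-triazol-2-yl](1-tosyl-1H-pyrrol-2-yl)methanone | COc1cc(Br)cc2[nH]cc(-c3cnn(C(=O)c4cccn4S(=O)(=O)c4ccc(C)cc4)n3)c12 | intermediate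
13 | [4-(6-bromo-4-methoxy-1H-indol-3-yl)-1H-1,2,3-triazol-1-yl](1-tosyl-1H-pyrrol-2-yl)methanone | COc1cc(Br)cc2[nH]cc(-c3cn(C(=O)c4cccn4S(=O)(=O)c4ccc(C)cc4)nn3)c12 | intermediate
14 | N-[(E)-2-(6-bromo-4-methoxy-1H-indol-3-yl)-2-diazoethylidene]-1-tosyl-1H-pyrrole-2-carboxamide | COc1cc(Br)cc2[nH]cc(C(=[N+]=[N-])/C=N/C(=O)c3cccn3S(=O)(=O)c3ccc(C)cc3)c12 | intermediate
15 | 6-bromo-4-methoxy-3-[2-(1-tosyl-1H-pyrrol-2-yl)-1,3-oxazol-5-yl]-1H-indole | COc1cc(Br)cc2[nH]cc(-c3cnc(-c4cccn4S(=O)(=O)c4ccc(C)cc4)o3)c12 | intermediate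
16 | 6-bromo-4-methoxy-3-[2-(1H-pyrrol-2-yl)-1,3-oxazol-5-yl]-1H-indole | COc1cc(Br)cc2[nH]cc(-c3cnc(-c4ccc[nH]4)o3)c12 | intermediate
17 | 6-bromo-4-methoxy-1-(triisopropylsilyl)-3-{2-[1-(triisopropylsilyl)-1H-pyrrol-2-yl]-1,3-oxazol-5-yl}-1H-indole | COc1cc(Br)cc2n([Si](C(C)C)(C(C)C)C(C)C)cc(-c3cnc(-c4cccn4[Si](C(C)C)(C(C)C)C(C)C)o3)c12 | intermediate
18 | {5-[6-bromo-4-methoxy-1-(triisopropylsilyl)-1H-indol-3-yl]-2-[1-(triisopropylsilyl)-1H-pyrrol-2-yl]-1,3-oxazol-4-yl}magnesium chloride | COc1cc(Br)cc2n([Si](C(C)C)(C(C)C)C(C)C)cc(-c3oc(-c4cccn4[Si](C(C)C)(C(C)C)C(C)C)nc3[Mg]Cl)c12 | intermediate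
19 | 6-bromo-3-{4-iodo-2-[1-(triisopropylsilyl)-1H-pyrrol-2-yl]-1,3-oxazol-5-yl}-4-methoxy-1-(triisopropylsilyl)-1H-indole | COc1cc(Br)cc2n([Si](C(C)C)(C(C)C)C(C)C)cc(-c3oc(-c4cccn4[Si](C(C)C)(C(C)C)C(C)C)nc3I)c12 | intermediate
20 | 6-bromo-3-[4-iodo-2-(1H-pyrrol-2-yl)-1,3-oxazol-5-yl]-4-methoxy-1H-indole | COc1cc(Br)cc2[nH]cc(-c3oc(-c4ccc[nH]4)nc3I)c12 | target

**Total step count:** 10 steps.
**Longest linear sequence:** 8 steps (1, 2, 3, 6, 7, 8, 9, 10). Steps 4 and 5 form the convergent side branch.

**Three steps most likely to fail**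

Step 6. Chloride, triflate or traces of water may take the cation before the acyl oxygen closes on it, so that the chain stays open. The acyl group may also be lost from the triazole by hydrolysis before dinitrogen leaves.

The fallback makes the open-chain outcome the goal and closes the ring in a separate dehydration. It sets out from 7 and 11. The acylation is run as in the route. Dinitrogen is then expelled with CF3SO3H in ClCH2CH2Cl that holds a few equivalents of water, so that water takes the cation and the enol ketonises. This is the known hydrolytic variant that leads to 2-acylamino ketones, and it should give N-[2-(6-bromo-4-methoxy-1H-indol-3-yl)-2-oxoethyl]-1-tosyl-1H-pyrrole-2-carboxamide F1. Robinson–Gabriel cyclodehydration of the ketone (POCl3, toluene, 90 °C), the classical entry to 5-(indol-3-yl)oxazoles, comes back to the route at 15.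

Step 9.
- Deprotonation may be incomplete.
- Deprotonation may take place at the benzenoid position between methoxy and bromine, or on the pyrrole.
- Excess iodine may attack the electron-rich N-silylpyrrole.

The fallback replaces deprotonation by electrophilic substitution on a substrate whose two azole nitrogens carry acceptors. It sets out from 15. The indole nitrogen is sulfonylated (NaH, TsCl, THF) to 6-bromo-4-methoxy-1-tosyl-3-[2-(1-tosyl-1H-pyrrol-2-yl)-1,3-oxazol-5-yl]-1H-indole F2. In this compound pyrrole and indole are deactivated. Both free benzenoid positions are flanked on each side. The enol-ether-like oxazole C4 is therefore the most accessible nucleophilic carbon, as in the known C4 halogenation of 2,5-diaryloxazoles. N-Iodosuccinimide with catalytic CF3CO2H in MeCN should then give 6-bromo-3-[4-iodo-2-(1-tosyl-1H-pyrrol-2-yl)-1,3-oxazol-5-yl]-4-methoxy-1-tosyl-1H-indole F3. NaOH in MeOH/THF at 60 °C removes both sulfonyl groups and reaches the route again at 20.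

Step 3.
- Azide may add slowly, because the indole nitrogen pushes electron density into the nitroalkene.
- Anionic oligomerisation of the nitroalkene may compete.
- Nitrosation by the released nitrite may compete.

The fallback builds the triazole from an alkyne instead and sets out from 1.
- Iodination at C3 (N-iodosuccinimide, DMF, 0 °C) gives 6-bromo-3-iodo-4-methoxy-1H-indole F4.
- Immediate protection (Boc2O, DMAP, CH2Cl2) gives tert-butyl 6-bromo-3-iodo-4-methoxy-1H-indole-1-carboxylate F5.
- Sonogashira coupling with trimethylsilylacetylene (PdCl2(PPh3)2, CuI, Et3N, rt) should react at C–I in preference to C–Br. It gives tert-butyl 6-bromo-4-methoxy-3-[(trimethylsilyl)ethynyl]-1H-indole-1-carboxylate F6.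
- K2CO3 in MeOH removes the silyl and the carbamate group to give 6-bromo-3-ethynyl-4-methoxy-1H-indole F7, which is used at once.
- Copper-catalysed azide–alkyne cycloaddition with Me3SiN3 (CuI, DMF/MeOH, 100 °C) delivers the NH-triazole and comes back to the route at 7.

**Further compounds**
F1 | step 6 | N-[2-(6-bromo-4-methoxy-1H-indol-3-yl)-2-oxoethyl]-1-tosyl-1H-pyrrole-2-carboxamide | COc1cc(Br)cc2[nH]cc(C(=O)CNC(=O)c3cccn3S(=O)(=O)c3ccc(C)cc3)c12
F2 | step 9 | 6-bromo-4-methoxy-1-tosyl-3-[2-(1-tosyl-1H-pyrrol-2-yl)-1,3-oxazol-5-yl]-1H-indole | COc1cc(Br)cc2n(S(=O)(=O)c3ccc(C)cc3)cc(-c3cnc(-c4cccn4S(=O)(=O)c4ccc(C)cc4)o3)c12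
F3 | step 9 | 6-bromo-3-[4-iodo-2-(1-tosyl-1H-pyrrol-2-yl)-1,3-oxazol-5-yl]-4-methoxy-1-tosyl-1H-indole | COc1cc(Br)cc2n(S(=O)(=O)c3ccc(C)cc3)cc(-c3oc(-c4cccn4S(=O)(=O)c4ccc(C)cc4)nc3I)c12
F4 | step 3 | 6-bromo-3-iodo-4-methoxy-1H-indole | COc1cc(Br)cc2[nH]cc(I)c12
F5 | step 3 | tert-butyl 6-bromo-3-iodo-4-methoxy-1H-indole-1-carboxylate | COc1cc(Br)cc2n(C(=O)OC(C)(C)C)cc(I)c12
F6 | step 3 | tert-butyl 6-bromo-4-methoxy-3-[(trimethylsilyl)ethynyl]-1H-indole-1-carboxylate | COc1cc(Br)cc2n(C(=O)OC(C)(C)C)cc(C#C[Si](C)(C)C)c12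
F7 | step 3 | 6-bromo-3-ethynyl-4-methoxy-1H-indole | COc1cc(Br)cc2[nH]cc(C#C)c12
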